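**Retrosynthetic overview**

1. N–C5 is formed last: a cyclic imine (1‑pyrroline) carrying a 4‑chlorobutyl arm on C9 is N‑alkylated to close the azepine, and loss of H9 gives the enamine (C1 is quaternary, so only one enamine can form).
2. N–C9a and C1–O: a Boc‑amino ketone is cyclodehydrated to a ring‑fused enecarbamate and epoxidised on its convex face, which sets the C1 carbinol. C5–C8 come from 4‑chlorobutanal by aldol condensation and hydrogenation at C9.
3. Carbocycle plus fused lactone: one amine‑catalysed [4+2] (vinylogous Michael, then Michael) between an acyclic (E)‑enone and 3‑methylfuran‑2(5H)‑one forms C10–C11 and C1–C12.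
4. Enone: vinyl Grignard opening of an N‑Boc pyrrolidinone, then cross‑metathesis. The pyrrolidinone–lactone comes from Boc‑L‑pyroglutamic acid by thioester/organozinc ketone synthesis and Felkin reduction–lactonisation.
5. Ring order: pyrrolidinone (chiral pool, later opened) → side lactone → carbocycle and fused lactone together → pyrroline → azepine.

Assumption: atom labels follow the usual tuberostemonine numbering (N4; C1–C3 pyrrolidine; C5–C9 azepine; C9a; C10–C12 carbocycle; C13/C14 fused lactone; C18–C21 side lactone), and the target is made exactly as drawn (1S,3S,10R,11R,12R,13S,18S,20S).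

**Route**

Step 1
Reactants: 1 Boc‑L‑pyroglutamic acid
Product: 2 S‑ethyl (2S)‑1‑Boc‑5‑oxopyrrolidine‑2‑carbothioate
Conditions: EtSH, DCC, DMAP (5 mol %), CH2Cl2, 0 °C to rt
Reagents that add atoms: ethanethiol (CCS)
Why: Steglich‑type DCC/DMAP thioesterification; the fully acylated nitrogen cannot form an oxazolone, so the L‑glutamate centre (future C3, S) is kept.

Step 2
Reactants: 2 S‑ethyl thioester; 3 methyl (2R)‑3‑bromo‑2‑methylpropanoate
Product: 5 Boc‑pyrrolidinone γ‑keto methyl ester, via organozinc bromide 4 (not isolated)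
Conditions: 3, Zn dust, LiCl, THF, 40 °C; then 2, PdCl2(PPh3)2 (5 mol %), THF–toluene, rt; 1 M HCl work‑up
Reagents that add atoms: none
Why: Fukuyama coupling — Pd(0) inserts into the C–S bond and the configurationally stable β‑zincio ester transfers its alkyl group, giving the ketone without touching the imide, the ester or either stereocentre (C20 comes from the bromo ester).

Step 3
Reactants: 5 Boc‑pyrrolidinone γ‑keto methyl ester
Product: 7 N‑Boc pyrrolidinone–lactone, via hydroxy ester 6 (not isolated)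
Conditions: L‑Selectride (1.05 equiv), THF, −78 °C; AcOH quench at −78 °C; then PPTS (cat.), CH2Cl2, rt
Reagents that add atoms: none
Why: Felkin–Anh reduction by a bulky hydride (attack anti to the N(Boc)(acyl) group of the α‑centre) gives the threo 18S carbinol, and acid‑catalysed lactonisation onto the methyl ester closes the cis‑2,4‑disubstituted γ‑lactone; the ketone is reduced much faster than the imide carbonyl at −78 °C, and the cold quench prevents Boc migration.

Step 4
Reactants: 7 N‑Boc pyrrolidinone–lactone; 8 vinylmagnesium bromide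
Product: 9 Boc‑amino vinyl ketone
Conditions: THF, −78 °C (1.1 equiv of 8); AcOH quench at −78 °C
Reagents that add atoms: none
Why: Grignard ring‑opening acylation of the imide‑like N‑Boc lactam carbonyl occurs at −78 °C, where the γ‑lactone is inert, and the chelated tetrahedral intermediate prevents a second addition.

Step 5
Reactants: 9 Boc‑amino vinyl ketone; 10 but‑1‑ene
Product: 11 Boc‑amino (E)‑enone
Conditions: Hoveyda–Grubbs II (3 mol %), but‑1‑ene (excess, condensed), CH2Cl2, 40 °C, sealed tube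
Reagents that add atoms: none
Why: Olefin cross‑metathesis of an electron‑poor vinyl ketone with a terminal alkene is E‑selective and installs the future C10 ethyl group.

Step 6
Reactants: 11 Boc‑amino (E)‑enone; 12 3‑methylfuran‑2(5H)‑one
Product: 14 ring‑A keto lactone, via butenolide adduct 13 (not isolated)
Conditions: 9‑amino‑9‑deoxy‑epi‑quinine (20 mol %), salicylic acid (40 mol %), toluene, 0 °C then 40 °C
Reagents that add atoms: none
Why: Proposed new method: one chiral primary‑amine salt runs an iminium‑then‑enamine relay — its iminium ion with 11 accepts the quinuclidine‑bound dienolate of 12 at C10 (vinylogous Michael; the shielded face is meant to set 10R,11R, and the quinidine‑derived pseudo‑enantiomer would give the opposite sense), the catalyst‑bound imine tautomerises to the C1 enamine, which closes 6‑exo onto the butenolide β‑carbon C12 on the only face the tether reaches (cis fusion), and the lactone enol is protonated from the convex face (13S, methyl endo); the closest known chemistry is primary‑amine‑catalysed direct vinylogous Michael addition of butenolides to enones and iminium–enamine double‑Michael (Robinson‑type) annulations.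

Step 7
Reactants: 14 ring‑A keto lactone; 15 4‑chlorobutanal
Product: 17 (E)‑4‑chlorobutylidene ketone, via aldol 16 (not isolated)
Conditions: Cy2BCl, Et3N, Et2O, −78 °C; then 15, −78 to −20 °C; crude aldol with MsCl, Et3N, CH2Cl2, 0 °C to rt
Reagents that add atoms: none
Why: Boron‑mediated aldol condensation — Cy2BCl/Et3N enolises only the ketone and only towards its single CH2 (C9), and mesylation/E1cB elimination gives the (E)‑alkylidene ketone that carries C5–C8 and the chloride needed later, without the strong base that would threaten the 13S centre.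

Step 8
Reactants: 17 (E)‑4‑chlorobutylidene ketone
Product: 18 4‑chlorobutyl ketone
Conditions: H2 (1 atm), 10 % Pd/C, EtOAc, rt
Reagents that add atoms: none
Why: Heterogeneous hydrogenation saturates the conjugated exocyclic C=C without touching the primary chloride, carbamate or lactones; the C9 epimer mixture is irrelevant because C9 becomes sp2 in step 10.

Step 9
Reactants: 18 4‑chlorobutyl ketone
Product: 20 α‑hydroxy ketone, via enecarbamate 19 (not isolated)
Conditions: PPTS (10 mol %), 4 Å MS, toluene, 80 °C; then DMDO (1.1 equiv), acetone–CH2Cl2, −40 to 0 °C; aq. NaHCO3 work‑up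
Reagents that add atoms: dimethyldioxirane (CC1(C)OO1); water (O)
Why: Acid‑catalysed cyclodehydration forms the N–C9a bond as the ring‑fused endocyclic enecarbamate (the exocyclic isomer suffers A(1,3) strain with Boc), DMDO epoxidises the electron‑rich C1=C9a bond from the convex face anti to the C12 lactone arm and the C3 substituent, and hydrolytic opening of the aminal epoxide returns the ketone with the C1–OH trans to C13 (1S) — a Rubottom‑type oxidation of an enecarbamate.

Step 10
Reactants: 20 α‑hydroxy ketone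
Product: 23 target CNP0179500.1, via ammonium trifluoroacetate 21 (not isolated), via hydroxy imine 22 (not isolated)
Conditions: TFA–CH2Cl2 (1:4), 0 °C to rt; evaporate; K2CO3, NaI (20 mol %), MeCN, 50 °C
Reagents that add atoms: none
Why: N‑Boc cleavage, condensation of the free amine with the C9a ketone to the 1‑pyrroline (C–N), 7‑exo‑tet N‑alkylation of the imine nitrogen by the iodide formed in situ (Finkelstein, C–N) and loss of the only available α‑proton (H9, since C1 is quaternary) give the tetrasubstituted enamine as a single regioisomer.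

**Compound list**

1 | (2S)‑1‑(tert‑butoxycarbonyl)‑5‑oxopyrrolidine‑2‑carboxylic acid (Boc‑L‑pyroglutamic acid) | CC(C)(C)OC(=O)N1C(=O)CC[C@H]1C(=O)O | starting material
2 | S‑ethyl (2S)‑1‑(tert‑butoxycarbonyl)‑5‑oxopyrrolidine‑2‑carbothioate | CC(C)(C)OC(=O)N1C(=O)CC[C@H]1C(=O)SCC | intermediate
3 | methyl (2R)‑3‑bromo‑2‑methylpropanoate | BrC[C@H](C)C(=O)OC | starting material
4 | [(2R)‑3‑methoxy‑2‑methyl‑3‑oxopropyl]zinc bromide | Br[Zn]C[C@H](C)C(=O)OC | intermediate
5 | tert‑butyl (2S)‑2‑[(3S)‑4‑methoxy‑3‑methyl‑4‑oxobutanoyl]‑5‑oxopyrrolidine‑1‑carboxylate | CC(C)(C)OC(=O)N1C(=O)CC[C@H]1C(=O)C[C@H](C)C(=O)OC | intermediate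
6 | tert‑butyl (2S)‑2‑[(1S,3S)‑1‑hydroxy‑4‑methoxy‑3‑methyl‑4‑oxobutyl]‑5‑oxopyrrolidine‑1‑carboxylate | CC(C)(C)OC(=O)N1C(=O)CC[C@H]1[C@@H](O)C[C@H](C)C(=O)OC | intermediate
7 | tert‑butyl (2S)‑2‑[(2S,4S)‑4‑methyl‑5‑oxooxolan‑2‑yl]‑5‑oxopyrrolidine‑1‑carboxylate | CC(C)(C)OC(=O)N1C(=O)CC[C@H]1[C@@H]1C[C@H](C)C(=O)O1 | intermediate
8 | vinylmagnesium bromide | C=C[Mg]Br | starting material
9 | tert‑butyl N‑[(1S)‑1‑[(2S,4S)‑4‑methyl‑5‑oxooxolan‑2‑yl]‑4‑oxohex‑5‑en‑1‑yl]carbamate | C=CC(=O)CC[C@H](NC(=O)OC(C)(C)C)[C@@H]1C[C@H](C)C(=O)O1 | intermediate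
10 | but‑1‑ene | C=CCC | starting material
11 | tert‑butyl N‑[(1S,5E)‑1‑[(2S,4S)‑4‑methyl‑5‑oxooxolan‑2‑yl]‑4‑oxooct‑5‑en‑1‑yl]carbamate | CC/C=C/C(=O)CC[C@H](NC(=O)OC(C)(C)C)[C@@H]1C[C@H](C)C(=O)O1 | intermediate
12 | 3‑methylfuran‑2(5H)‑one | CC1=CCOC1=O | starting material
13 | tert‑butyl N‑[(1S,6R)‑6‑[(2R)‑4‑methyl‑5‑oxo‑2,5‑dihydrofuran‑2‑yl]‑1‑[(2S,4S)‑4‑methyl‑5‑oxooxolan‑2‑yl]‑4‑oxooctan‑1‑yl]carbamate | CC[C@H](CC(=O)CC[C@H](NC(=O)OC(C)(C)C)[C@@H]1C[C@H](C)C(=O)O1)[C@H]1OC(=O)C(C)=C1 | intermediate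
14 | tert‑butyl N‑[(1S)‑2‑[(3S,3aR,4S,7R,7aR)‑7‑ethyl‑3‑methyl‑2,5‑dioxooctahydro‑1‑benzofuran‑4‑yl]‑1‑[(2S,4S)‑4‑methyl‑5‑oxooxolan‑2‑yl]ethyl]carbamate (cis‑fused; ethyl, lactone O and lactone C all cis; the C4–H epimer drawn is the equatorial one and is erased in step 9) | CC[C@@H]1CC(=O)[C@@H](C[C@H](NC(=O)OC(C)(C)C)[C@@H]2C[C@H](C)C(=O)O2)[C@H]2[C@@H]1OC(=O)[C@H]2C | intermediate
15 | 4‑chlorobutanal | O=CCCCCl | starting material
16 | 6‑(4‑chloro‑1‑hydroxybutyl) derivative of 14 (aldol; mixture at C6 and the carbinol carbon) | CC[C@@H]1C(C(O)CCCCl)C(=O)[C@@H](C[C@H](NC(=O)OC(C)(C)C)[C@@H]2C[C@H](C)C(=O)O2)[C@H]2[C@@H]1OC(=O)[C@H]2C | intermediate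
17 | (6E)‑6‑(4‑chlorobutylidene) derivative of 14 | CC[C@@H]1/C(=C\CCCCl)C(=O)[C@@H](C[C@H](NC(=O)OC(C)(C)C)[C@@H]2C[C@H](C)C(=O)O2)[C@H]2[C@@H]1OC(=O)[C@H]2C | intermediate
18 | 6‑(4‑chlorobutyl) derivative of 14 (C6 epimers) | CC[C@@H]1C(CCCCCl)C(=O)[C@@H](C[C@H](NC(=O)OC(C)(C)C)[C@@H]2C[C@H](C)C(=O)O2)[C@H]2[C@@H]1OC(=O)[C@H]2C | intermediate
19 | ring‑fused N‑Boc 2‑pyrroline from 18 (endocyclic C1=C9a enecarbamate; C9 epimers) | CC[C@@H]1C(CCCCCl)C2=C(C[C@H](N2C(=O)OC(C)(C)C)[C@@H]3C[C@H](C)C(=O)O3)[C@H]3[C@@H]1OC(=O)[C@H]3C | intermediate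
20 | tert‑butyl N‑[(1S)‑2‑[(3S,3aR,4S,7R,7aR)‑6‑(4‑chlorobutyl)‑7‑ethyl‑4‑hydroxy‑3‑methyl‑2,5‑dioxooctahydro‑1‑benzofuran‑4‑yl]‑1‑[(2S,4S)‑4‑methyl‑5‑oxooxolan‑2‑yl]ethyl]carbamate (C6 epimers; in equilibrium with its cyclic N‑Boc hemiaminal) | CC[C@@H]1C(CCCCCl)C(=O)[C@](O)(C[C@H](NC(=O)OC(C)(C)C)[C@@H]2C[C@H](C)C(=O)O2)[C@H]2[C@@H]1OC(=O)[C@H]2C | intermediate
21 | primary ammonium trifluoroacetate of Boc‑free 20 | CC[C@@H]1C(CCCCCl)C(=O)[C@](O)(C[C@H]([NH3+])[C@@H]2C[C@H](C)C(=O)O2)[C@H]2[C@@H]1OC(=O)[C@H]2C.[O-]C(=O)C(F)(F)F | intermediate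
22 | hydroxy 1‑pyrroline (N=C9a cyclic imine; 1S,3S,10R,11R,12R,13S,18S,20S; C9 epimers) with the 4‑chlorobutyl arm on C9 | CC[C@@H]1C(CCCCCl)C2=N[C@H]([C@@H]3C[C@H](C)C(=O)O3)C[C@]2(O)[C@H]2[C@@H]1OC(=O)[C@H]2C | intermediate
23 | CNP0179500.1 (1S,3S,10R,11R,12R,13S,18S,20S) | CC[C@@H]1C2=C3N(CCCC2)[C@H]([C@@H]2C[C@H](C)C(=O)O2)C[C@]3(O)[C@H]2[C@@H]1OC(=O)[C@H]2C | target

**Step count and risks**

Total steps: 10. Longest linear sequence: 10 (from Boc‑L‑pyroglutamic acid; every other building block is purchased and added directly).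

The three steps most likely to fail:

1. Step 6 (the proposed annulation). The risks are the wrong C10/C11 diastereomer, or a stalled ring closure. Fallback with known chemistry, setting out from 11 and coming back at 14: the relay is cut into two separately precedented operations. Enone 11 and 12 are combined with the same cinchona primary‑amine salt at −20 °C in CHCl3, where only the iminium‑catalysed direct vinylogous Michael addition of the butenolide to the enone proceeds, and adduct 13 is isolated and purified as the 10R,11R diastereomer. Adduct 13 is then cyclised by a base‑mediated intramolecular 6‑exo Michael addition of the ketone enolate onto the butenolide (DBU 0.3 equiv, MeCN, −20 °C, AcOH quench), which gives 14. This fallback makes no compound outside the list (F0).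

2. Step 7 (aldol condensation at C9). The risks are incomplete or unselective enolisation next to the carbamate, and self‑condensation or cyclisation of 4‑chlorobutanal. Fallback setting out from 14 and coming back at 18: the C9 chain is brought in by allylation and metathesis instead of an aldol. Pd(PPh3)4/pyrrolidine‑catalysed α‑allylation with allyl acetate (enamine/π‑allyl dual catalysis, DMSO, rt) gives the 6‑allyl ketone F1. Cross‑metathesis with allyl chloride (Hoveyda–Grubbs II, CH2Cl2, 40 °C) gives the (E)‑4‑chlorobut‑2‑enyl ketone F2. Diimide reduction (2‑nitrobenzenesulfonylhydrazide, Et3N, CH2Cl2, rt) saturates the alkene without hydrogenolysis of the allylic chloride and gives 18.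

3. Step 9 (enecarbamate formation and epoxidation). The risks are deprotonation towards C9 (exocyclic enecarbamate, hydroxylation at the wrong carbon) and incomplete facial control. Fallback setting out from 17 and coming back at 20 (it replaces steps 8 and 9): while C9 is still blocked as the alkylidene, C1–H is the only α‑hydrogen. TMSOTf, Et3N, CH2Cl2, −78 °C gives the cross‑conjugated trimethylsilyl dienol ether F3. Rubottom oxidation with DMDO (acetone, −78 °C, citric acid work‑up), again on the face anti to the lactone, gives the α‑hydroxy enone F4. Hydrogenation as in step 8 (H2, Pd/C, EtOAc) then gives 20.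

Further compounds

F0 | step 6 | none | none
F1 | step 7 | 6‑(prop‑2‑en‑1‑yl) derivative of 14 (C6 epimers) | CC[C@@H]1C(CC=C)C(=O)[C@@H](C[C@H](NC(=O)OC(C)(C)C)[C@@H]2C[C@H](C)C(=O)O2)[C@H]2[C@@H]1OC(=O)[C@H]2C
F2 | step 7 | 6‑[(2E)‑4‑chlorobut‑2‑en‑1‑yl] derivative of 14 (C6 epimers) | CC[C@@H]1C(C/C=C/CCl)C(=O)[C@@H](C[C@H](NC(=O)OC(C)(C)C)[C@@H]2C[C@H](C)C(=O)O2)[C@H]2[C@@H]1OC(=O)[C@H]2C
F3 | step 9 | trimethylsilyl dienol ether of 17 (C1=C9a–OSiMe3, C9=C8 retained) | CC[C@@H]1/C(=C\CCCCl)C(O[Si](C)(C)C)=C(C[C@H](NC(=O)OC(C)(C)C)[C@@H]2C[C@H](C)C(=O)O2)[C@H]2[C@@H]1OC(=O)[C@H]2C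
F4 | step 9 | 4‑hydroxy derivative of 17 (α‑hydroxy enone, OH trans to the lactone C3a–C3 bond) | CC[C@@H]1/C(=C\CCCCl)C(=O)[C@](O)(C[C@H](NC(=O)OC(C)(C)C)[C@@H]2C[C@H](C)C(=O)O2)[C@H]2[C@@H]1OC(=O)[C@H]2C
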